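**Plan**
1. Ring atoms are numbered as in 7‑oxabicyclo[4.1.0]hept‑3‑ene‑2,5‑dione (C1 = oxirane carbon with the side chain, C2/C5 = ketones, C3=C4 alkene with CH2OAc on C4, C6 = oxirane CH); side chain C1' (carbinol) to C6' (CHO). Retrosynthesis: mask C2=O as a dimethyl ketal, cut the dienal at C2'=C3' and C4'=C5' (two Wittig reactions), trace CH2OAc to an ester, then cut the ring at the C3=C4 alkene and at the C1–C6 oxirane C–C bond.
2. Enabling feature: C4 and C6 are both α to the C5 ketone, and each is bonded to a carbon (C3, C1) that flanks C2. C3=C4 is therefore a Knoevenagel retron and C1–C6 an α,β‑epoxy‑ketone (Darzens) retron, so the carbocycle is the sum of the C4–C5–C6 dinucleophile ethyl 4‑chloroacetoacetate and a C3–C2–C1 aldehyde/ketal/ketone dielectrophile.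
3. Forward: the C3–C2–C1 chain is built on (S)‑glyceraldehyde acetonide with 1‑methoxyvinyllithium (steps 1–3); a one‑pot annulation closes the cyclohexenone and the oxirane together (step 4); ester to CH2OAc (5–7); side chain by acetonide cleavage, acetylation, oxidation and two Wittig homologations (8–12); ketal hydrolysis last (13).
4. Stereochemistry: C1' (S) is the dioxolane carbon of 1; it sets C1 (R) by chelation‑controlled aldol addition in step 4; C6 (S) follows from the obligatory cis ring fusion; both side‑chain alkenes are E from stabilised ylides.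

Key step: step 4

Remark: the stereochemical outcome of step 4 assumes that divalent magnesium chelates the ketone with the α‑oxygen of the dioxolane; the fallback for step 4 relies on the same chelate.

**Step 1**
Reactants: 1 (S)‑2,2‑dimethyl‑1,3‑dioxolane‑4‑carbaldehyde; 2 methyl vinyl ether
Product: 4 (1RS)‑1‑[(4S)‑2,2‑dimethyl‑1,3‑dioxolan‑4‑yl]‑2‑methoxyprop‑2‑en‑1‑ol, via 1‑methoxyvinyllithium 3 (not isolated)
Conditions: 2, t‑BuLi, THF, −78 → 0 °C; then 1, −78 °C; H2O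
Reagents that add atoms: none
Why: Lithiated methyl vinyl ether is an acyl‑anion equivalent that adds 1,2 to the aldehyde (organolithium addition); the new carbinol centre is oxidised in step 3, so its configuration does not matter, and the dioxolane stereocentre is untouched.

**Step 2**
Reactants: 4
Product: 5 (1RS)‑1‑[(4S)‑2,2‑dimethyl‑1,3‑dioxolan‑4‑yl]‑2,2‑dimethoxypropane‑1,3‑diol
Conditions: dimethyldioxirane (acetone), CH2Cl2/MeOH, −40 → 0 °C
Reagents that add atoms: dimethyldioxirane CC1(C)OO1; methanol CO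
Why: Epoxidation of the electron‑rich enol ether by the neutral dioxirane and methanolysis of the 2‑methoxyoxirane at its acetal carbon (enol‑ether epoxidation/solvolysis) should give the α‑hydroxy dimethyl ketal without acid that would hydrolyse the enol ether.

**Step 3**
Reactants: 5
Product: 6 3‑[(4S)‑2,2‑dimethyl‑1,3‑dioxolan‑4‑yl]‑2,2‑dimethoxy‑3‑oxopropanal
Conditions: Dess–Martin periodinane (2.5 equiv), CH2Cl2, 0 °C → rt
Reagents that add atoms: none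
Why: Dess–Martin oxidation converts the primary and the secondary alcohol into aldehyde and ketone in one operation without base, so the α‑alkoxy ketone is not epimerised, and the quaternary ketal carbon between the two carbonyls cannot enolise.

**Step 4**
Reactants: 6; 7 ethyl 4‑chloro‑3‑oxobutanoate (ethyl 4‑chloroacetoacetate)
Product: 10 ethyl (1R,6S)‑1‑[(4S)‑2,2‑dimethyl‑1,3‑dioxolan‑4‑yl]‑2,2‑dimethoxy‑5‑oxo‑7‑oxabicyclo[4.1.0]hept‑3‑ene‑4‑carboxylate, via Knoevenagel adduct 8 (not isolated), via trans‑chlorohydrin 9 (not isolated)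
Conditions: piperidine (cat.), AcOH (cat.), 4 Å MS, CH2Cl2, 0 °C → rt; then MgBr2·OEt2, i‑Pr2NEt, −40 °C → rt
Reagents that add atoms: none
Why: Proposed new method: the amine catalyses Knoevenagel condensation of the active methylene of 7 with the aldehyde of 6 (C3=C4 bond) to the alkylidene keto ester 8, whose geometric isomers equilibrate by reversible conjugate addition; MgBr2 and i‑Pr2NEt then enolise the chloromethyl ketone of the chelated 1,3‑dicarbonyl unit, the enolate adds to the ketone (C1–C6 bond) to give chlorohydrin 9, and the magnesium alkoxide displaces the anti chloride to give the oxirane, an intramolecular Darzens reaction. The closest known reaction types are the Knoevenagel/aldol [3+3] cyclocondensation of acetoacetates with 1,3‑dicarbonyl compounds and the amine‑catalysed Michael/aldol/intramolecular SN2 annulation of γ‑chloro‑β‑keto esters with enals, which gives epoxycyclohexanones; new are the Knoevenagel entry, the ketone acceptor and the fully substituted oxirane carbon. The carbocycle closes by a 6‑(enolendo)‑exo‑trig aldol addition and the oxirane by a 3‑exo‑tet substitution. C1 is set by chelation control: divalent magnesium bridges the ketone oxygen and the α‑oxygen of the (4S)‑dioxolane, and the enolate adds to the face opposite the dioxolane CH2 group, which gives 1R; C6 has no freedom, since the oxirane can only be cis‑fused and a cis‑chlorohydrin epimerises through its enol before closure. The step needs aldehyde‑over‑ketone selectivity in the condensation and C6‑over‑C1' enolisation afterwards: the ketal carbon C2 makes the aldehyde non‑enolisable and keeps the two carbonyls of 6 apart, and the CH2Cl group is the only acidic site left on the magnesium‑chelated keto ester.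

**Step 5**
Reactants: 10
Product: 11 (1R,5RS,6R)‑1‑[(4S)‑2,2‑dimethyl‑1,3‑dioxolan‑4‑yl]‑4‑(hydroxymethyl)‑2,2‑dimethoxy‑7‑oxabicyclo[4.1.0]hept‑3‑en‑5‑ol
Conditions: i‑Bu2AlH (excess), CH2Cl2, −78 °C; aq. potassium sodium tartrate
Reagents that add atoms: none
Why: Hydride reduction with i‑Bu2AlH at low temperature should reduce the ketone 1,2 and the ester to the primary allylic alcohol while ketal, acetonide and oxirane survive; the ring carbinol centre is removed again in step 7.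

**Step 6**
Reactants: 11
Product: 12 [(1R,5RS,6R)‑1‑[(4S)‑2,2‑dimethyl‑1,3‑dioxolan‑4‑yl]‑5‑hydroxy‑2,2‑dimethoxy‑7‑oxabicyclo[4.1.0]hept‑3‑en‑4‑yl]methyl acetate
Conditions: AcCl (1.05 equiv), 2,4,6‑collidine, CH2Cl2, −78 °C
Reagents that add atoms: acetyl chloride CC(=O)Cl
Why: Selective acylation: the unhindered primary allylic alcohol is acetylated much faster than the secondary alcohol flanked by the oxirane.

**Step 7**
Reactants: 12
Product: 13 [(1R,6S)‑1‑[(4S)‑2,2‑dimethyl‑1,3‑dioxolan‑4‑yl]‑2,2‑dimethoxy‑5‑oxo‑7‑oxabicyclo[4.1.0]hept‑3‑en‑4‑yl]methyl acetate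
Conditions: Dess–Martin periodinane, CH2Cl2, rt
Reagents that add atoms: none
Why: Dess–Martin oxidation returns the ring alcohol to the enone without touching the oxirane, the acetate or the ketals.

**Step 8**
Reactants: 13
Product: 14 [(1R,6S)‑1‑[(1S)‑1,2‑dihydroxyethyl]‑2,2‑dimethoxy‑5‑oxo‑7‑oxabicyclo[4.1.0]hept‑3‑en‑4‑yl]methyl acetate
Conditions: pyridinium p‑toluenesulfonate (cat.), MeOH, rt
Reagents that add atoms: none
Why: Acid‑catalysed transketalisation to methanol removes the terminal acetonide, while the ring dimethyl ketal only exchanges degenerately with the solvent and its oxocarbenium ion is disfavoured by the flanking oxirane and enone.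

**Step 9**
Reactants: 14
Product: 16 (1S)‑1‑[(1R,6S)‑4‑(acetoxymethyl)‑2,2‑dimethoxy‑5‑oxo‑7‑oxabicyclo[4.1.0]hept‑3‑en‑1‑yl]‑2‑(tert‑butyldimethylsilyloxy)ethyl acetate, via mono‑silyl ether 15 (not isolated)
Conditions: t‑BuMe2SiCl, imidazole, CH2Cl2, 0 °C; then Ac2O, DMAP (cat.), rt
Reagents that add atoms: tert‑butyldimethylsilyl chloride CC(C)(C)[Si](C)(C)Cl; acetic anhydride CC(=O)OC(C)=O
Why: The primary hydroxyl is silylated selectively for steric reasons and the remaining secondary hydroxyl is acetylated in the same flask (DMAP‑catalysed acylation), which installs the final C1' acetate.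

**Step 10**
Reactants: 16
Product: 17 (1S)‑1‑[(1R,6S)‑4‑(acetoxymethyl)‑2,2‑dimethoxy‑5‑oxo‑7‑oxabicyclo[4.1.0]hept‑3‑en‑1‑yl]‑2‑hydroxyethyl acetate
Conditions: HF·pyridine, pyridine, THF, 0 °C
Reagents that add atoms: none
Why: Buffered HF·pyridine cleaves the primary silyl ether under mildly acidic conditions that suppress 1,2‑acetyl migration and leave the epoxy enone and both acetates intact.

**Step 11**
Reactants: 17; 18 2‑(triphenylphosphoranylidene)propanal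
Product: 20 (1S,2E)‑1‑[(1R,6S)‑4‑(acetoxymethyl)‑2,2‑dimethoxy‑5‑oxo‑7‑oxabicyclo[4.1.0]hept‑3‑en‑1‑yl]‑3‑methyl‑4‑oxobut‑2‑en‑1‑yl acetate, via α‑acetoxy aldehyde 19 (not isolated)
Conditions: Dess–Martin periodinane, CH2Cl2, 0 °C; filter, concentrate; then 18, toluene, 60 °C
Reagents that add atoms: none
Why: Dess–Martin oxidation gives the α‑acetoxy aldehyde, which is trapped without isolation in a Wittig reaction; the stabilised ylide gives the E trisubstituted enal and is too weakly basic to epimerise C1' or to open the oxirane by enolisation.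

**Step 12**
Reactants: 20; 21 (triphenylphosphoranylidene)acetaldehyde
Product: 22 (1S,2E,4E)‑1‑[(1R,6S)‑4‑(acetoxymethyl)‑2,2‑dimethoxy‑5‑oxo‑7‑oxabicyclo[4.1.0]hept‑3‑en‑1‑yl]‑3‑methyl‑6‑oxohexa‑2,4‑dien‑1‑yl acetate
Conditions: 21 (1.2 equiv), toluene, 50 °C
Reagents that add atoms: none
Why: Wittig reaction of the enal with the stabilised formylmethylene ylide adds two carbons as an E alkene; a small excess and moderate temperature are meant to limit a second homologation.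

**Step 13**
Reactants: 22
Product: 23 (1S,2E,4E)‑1‑[(1R,6S)‑4‑(acetoxymethyl)‑2,5‑dioxo‑7‑oxabicyclo[4.1.0]hept‑3‑en‑1‑yl]‑3‑methyl‑6‑oxohexa‑2,4‑dien‑1‑yl acetate (target)
Conditions: CF3CO2H, H2O, CH2Cl2, 0 °C
Reagents that add atoms: water O
Why: Acetal hydrolysis of the dimethyl ketal unveils the C2 ketone last, because the epoxy enedione would not survive the nucleophilic and basic steps before it, whereas acetates, oxirane and dienal should tolerate brief cold aqueous acid.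

**Compound list**
1 | (S)‑2,2‑dimethyl‑1,3‑dioxolane‑4‑carbaldehyde | O=C[C@@H]1COC(C)(C)O1 | starting material
2 | methyl vinyl ether | C=COC | starting material
3 | 1‑methoxyvinyllithium | [Li]C(=C)OC | intermediate
4 | (1RS)‑1‑[(4S)‑2,2‑dimethyl‑1,3‑dioxolan‑4‑yl]‑2‑methoxyprop‑2‑en‑1‑ol | C=C(OC)C(O)[C@@H]1COC(C)(C)O1 | intermediate
5 | (1RS)‑1‑[(4S)‑2,2‑dimethyl‑1,3‑dioxolan‑4‑yl]‑2,2‑dimethoxypropane‑1,3‑diol | OCC(OC)(OC)C(O)[C@@H]1COC(C)(C)O1 | intermediate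
6 | 3‑[(4S)‑2,2‑dimethyl‑1,3‑dioxolan‑4‑yl]‑2,2‑dimethoxy‑3‑oxopropanal | O=CC(OC)(OC)C(=O)[C@@H]1COC(C)(C)O1 | intermediate
7 | ethyl 4‑chloro‑3‑oxobutanoate | CCOC(=O)CC(=O)CCl | starting material
8 | ethyl (2E)‑2‑(chloroacetyl)‑5‑[(4S)‑2,2‑dimethyl‑1,3‑dioxolan‑4‑yl]‑4,4‑dimethoxy‑5‑oxopent‑2‑enoate | ClCC(=O)/C(C(=O)OCC)=C\C(OC)(OC)C(=O)[C@@H]1COC(C)(C)O1 | intermediate
9 | ethyl (4S,5R)‑5‑chloro‑4‑[(4S)‑2,2‑dimethyl‑1,3‑dioxolan‑4‑yl]‑4‑hydroxy‑3,3‑dimethoxy‑6‑oxocyclohex‑1‑ene‑1‑carboxylate | CCOC(=O)C1=CC(OC)(OC)[C@@](O)([C@@H]3COC(C)(C)O3)[C@@H](Cl)C1=O | intermediate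
10 | ethyl (1R,6S)‑1‑[(4S)‑2,2‑dimethyl‑1,3‑dioxolan‑4‑yl]‑2,2‑dimethoxy‑5‑oxo‑7‑oxabicyclo[4.1.0]hept‑3‑ene‑4‑carboxylate | CCOC(=O)C1=CC(OC)(OC)[C@]2([C@@H]3COC(C)(C)O3)O[C@@H]2C1=O | intermediate
11 | (1R,5RS,6R)‑1‑[(4S)‑2,2‑dimethyl‑1,3‑dioxolan‑4‑yl]‑4‑(hydroxymethyl)‑2,2‑dimethoxy‑7‑oxabicyclo[4.1.0]hept‑3‑en‑5‑ol | OCC1=CC(OC)(OC)[C@]2([C@@H]3COC(C)(C)O3)O[C@@H]2C1O | intermediate
12 | [(1R,5RS,6R)‑1‑[(4S)‑2,2‑dimethyl‑1,3‑dioxolan‑4‑yl]‑5‑hydroxy‑2,2‑dimethoxy‑7‑oxabicyclo[4.1.0]hept‑3‑en‑4‑yl]methyl acetate | CC(=O)OCC1=CC(OC)(OC)[C@]2([C@@H]3COC(C)(C)O3)O[C@@H]2C1O | intermediate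
13 | [(1R,6S)‑1‑[(4S)‑2,2‑dimethyl‑1,3‑dioxolan‑4‑yl]‑2,2‑dimethoxy‑5‑oxo‑7‑oxabicyclo[4.1.0]hept‑3‑en‑4‑yl]methyl acetate | CC(=O)OCC1=CC(OC)(OC)[C@]2([C@@H]3COC(C)(C)O3)O[C@@H]2C1=O | intermediate
14 | [(1R,6S)‑1‑[(1S)‑1,2‑dihydroxyethyl]‑2,2‑dimethoxy‑5‑oxo‑7‑oxabicyclo[4.1.0]hept‑3‑en‑4‑yl]methyl acetate | CC(=O)OCC1=CC(OC)(OC)[C@]2([C@@H](O)CO)O[C@@H]2C1=O | intermediate
15 | [(1R,6S)‑1‑[(1S)‑2‑(tert‑butyldimethylsilyloxy)‑1‑hydroxyethyl]‑2,2‑dimethoxy‑5‑oxo‑7‑oxabicyclo[4.1.0]hept‑3‑en‑4‑yl]methyl acetate | CC(=O)OCC1=CC(OC)(OC)[C@]2([C@@H](O)CO[Si](C)(C)C(C)(C)C)O[C@@H]2C1=O | intermediate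
16 | (1S)‑1‑[(1R,6S)‑4‑(acetoxymethyl)‑2,2‑dimethoxy‑5‑oxo‑7‑oxabicyclo[4.1.0]hept‑3‑en‑1‑yl]‑2‑(tert‑butyldimethylsilyloxy)ethyl acetate | CC(=O)OCC1=CC(OC)(OC)[C@]2([C@H](CO[Si](C)(C)C(C)(C)C)OC(C)=O)O[C@@H]2C1=O | intermediate
17 | (1S)‑1‑[(1R,6S)‑4‑(acetoxymethyl)‑2,2‑dimethoxy‑5‑oxo‑7‑oxabicyclo[4.1.0]hept‑3‑en‑1‑yl]‑2‑hydroxyethyl acetate | CC(=O)OCC1=CC(OC)(OC)[C@]2([C@H](CO)OC(C)=O)O[C@@H]2C1=O | intermediate
18 | 2‑(triphenylphosphoranylidene)propanal | CC(C=O)=P(c1ccccc1)(c1ccccc1)c1ccccc1 | starting material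
19 | (1R)‑1‑[(1R,6S)‑4‑(acetoxymethyl)‑2,2‑dimethoxy‑5‑oxo‑7‑oxabicyclo[4.1.0]hept‑3‑en‑1‑yl]‑2‑oxoethyl acetate | CC(=O)OCC1=CC(OC)(OC)[C@]2([C@H](C=O)OC(C)=O)O[C@@H]2C1=O | intermediate
20 | (1S,2E)‑1‑[(1R,6S)‑4‑(acetoxymethyl)‑2,2‑dimethoxy‑5‑oxo‑7‑oxabicyclo[4.1.0]hept‑3‑en‑1‑yl]‑3‑methyl‑4‑oxobut‑2‑en‑1‑yl acetate | CC(=O)OCC1=CC(OC)(OC)[C@]2([C@H](/C=C(C)/C=O)OC(C)=O)O[C@@H]2C1=O | intermediate
21 | (triphenylphosphoranylidene)acetaldehyde | O=CC=P(c1ccccc1)(c1ccccc1)c1ccccc1 | starting material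
22 | (1S,2E,4E)‑1‑[(1R,6S)‑4‑(acetoxymethyl)‑2,2‑dimethoxy‑5‑oxo‑7‑oxabicyclo[4.1.0]hept‑3‑en‑1‑yl]‑3‑methyl‑6‑oxohexa‑2,4‑dien‑1‑yl acetate | CC(=O)OCC1=CC(OC)(OC)[C@]2([C@H](/C=C(C)/C=C/C=O)OC(C)=O)O[C@@H]2C1=O | intermediate
23 | (1S,2E,4E)‑1‑[(1R,6S)‑4‑(acetoxymethyl)‑2,5‑dioxo‑7‑oxabicyclo[4.1.0]hept‑3‑en‑1‑yl]‑3‑methyl‑6‑oxohexa‑2,4‑dien‑1‑yl acetate | CC(=O)OCC1=CC(=O)[C@]2([C@H](/C=C(C)/C=C/C=O)OC(C)=O)O[C@@H]2C1=O | target

**Totals**
Total steps: 13. Longest linear sequence: 13 steps (from 1).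

**Steps most likely to fail**

Step 4 (Proposed new method). The annulation may fail in three ways: retro‑Claisen loss of the formyl group of 6 under the amine; conjugate addition or furanone‑forming O‑alkylation of adduct 8 outrunning the aldol closure; and poor facial selectivity if an open transition state or enolisation of the chelated ketone competes with the chelate. The fallback builds the same two bonds stepwise with known reactions, oxirane‑side C–C bond first and alkene last, setting out from 5 and coming back at 10. Diol 5 is silylated at the primary hydroxyl (t‑BuMe2SiCl, imidazole) to give (1RS)‑3‑(tert‑butyldimethylsilyloxy)‑1‑[(4S)‑2,2‑dimethyl‑1,3‑dioxolan‑4‑yl]‑2,2‑dimethoxypropan‑1‑ol F1, and Dess–Martin oxidation gives the ketone 3‑(tert‑butyldimethylsilyloxy)‑1‑[(4S)‑2,2‑dimethyl‑1,3‑dioxolan‑4‑yl]‑2,2‑dimethoxypropan‑1‑one F2. Ester 7 is converted (Me3SiCl, Et3N) into ethyl 4‑chloro‑3‑(trimethylsilyloxy)but‑2‑enoate F3 and then (LDA, Me3SiCl) into 4‑chloro‑1‑ethoxy‑1,3‑bis(trimethylsilyloxy)buta‑1,3‑diene F4. A MgBr2·OEt2‑promoted, chelation‑controlled vinylogous Mukaiyama aldol addition of the chlorine‑bearing terminus of F4 to F2 should give, after aqueous work‑up, the chlorohydrin ethyl (4RS,5S)‑7‑(tert‑butyldimethylsilyloxy)‑4‑chloro‑5‑[(4S)‑2,2‑dimethyl‑1,3‑dioxolan‑4‑yl]‑5‑hydroxy‑6,6‑dimethoxy‑3‑oxoheptanoate F5. HF·pyridine frees the primary alcohol ethyl (4RS,5S)‑4‑chloro‑5‑[(4S)‑2,2‑dimethyl‑1,3‑dioxolan‑4‑yl]‑5,7‑dihydroxy‑6,6‑dimethoxy‑3‑oxoheptanoate F6, and Dess–Martin oxidation gives the aldehyde ethyl (4RS,5S)‑4‑chloro‑5‑[(4S)‑2,2‑dimethyl‑1,3‑dioxolan‑4‑yl]‑5‑hydroxy‑6,6‑dimethoxy‑3,7‑dioxoheptanoate F7. Piperidinium acetate then closes the ring by intramolecular Knoevenagel condensation to 9, and i‑Pr2NEt closes the oxirane to 10 as in step 4.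

Step 11. The α‑acetoxy aldehyde 19 may epimerise at C1' or open the oxirane by enolisation, and the acetyl group of 17 may migrate to the primary hydroxyl before oxidation. The fallback avoids the acetate at the aldehyde stage, setting out from 14 and coming back at 20. TEMPO (cat.) with PhI(OAc)2 oxidises only the primary hydroxyl of diol 14 in the presence of ylide 18, so that [(1R,6S)‑1‑[(1R)‑1‑hydroxy‑2‑oxoethyl]‑2,2‑dimethoxy‑5‑oxo‑7‑oxabicyclo[4.1.0]hept‑3‑en‑4‑yl]methyl acetate F8 is olefinated as it forms to [(1R,6S)‑1‑[(1S,2E)‑1‑hydroxy‑3‑methyl‑4‑oxobut‑2‑en‑1‑yl]‑2,2‑dimethoxy‑5‑oxo‑7‑oxabicyclo[4.1.0]hept‑3‑en‑4‑yl]methyl acetate F9. Acetylation (Ac2O, pyridine) then gives 20.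

Step 12. The product dienal may be homologated a second time by the formylmethylene ylide, giving trienal mixtures. The fallback uses a masked two‑carbon ylide, setting out from 20 and coming back at 23. Wittig reaction with the ylide from tributyl(1,3‑dioxolan‑2‑ylmethyl)phosphonium bromide and KOt‑Bu (THF, −78 °C, ylide pre‑formed) should give (1S,2E,4E)‑1‑[(1R,6S)‑4‑(acetoxymethyl)‑2,2‑dimethoxy‑5‑oxo‑7‑oxabicyclo[4.1.0]hept‑3‑en‑1‑yl]‑5‑(1,3‑dioxolan‑2‑yl)‑3‑methylpenta‑2,4‑dien‑1‑yl acetate F10, which cannot react again. The acid of step 13 then hydrolyses the dioxolane and the ring ketal together to give 23.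

**Further compounds**
F1 | step 4 | (1RS)‑3‑(tert‑butyldimethylsilyloxy)‑1‑[(4S)‑2,2‑dimethyl‑1,3‑dioxolan‑4‑yl]‑2,2‑dimethoxypropan‑1‑ol | CC(C)(C)[Si](C)(C)OCC(OC)(OC)C(O)[C@@H]1COC(C)(C)O1
F2 | step 4 | 3‑(tert‑butyldimethylsilyloxy)‑1‑[(4S)‑2,2‑dimethyl‑1,3‑dioxolan‑4‑yl]‑2,2‑dimethoxypropan‑1‑one | CC(C)(C)[Si](C)(C)OCC(OC)(OC)C(=O)[C@@H]1COC(C)(C)O1
F3 | step 4 | ethyl 4‑chloro‑3‑(trimethylsilyloxy)but‑2‑enoate | CCOC(=O)C=C(CCl)O[Si](C)(C)C
F4 | step 4 | 4‑chloro‑1‑ethoxy‑1,3‑bis(trimethylsilyloxy)buta‑1,3‑diene | CCOC(O[Si](C)(C)C)=CC(O[Si](C)(C)C)=CCl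
F5 | step 4 | ethyl (4RS,5S)‑7‑(tert‑butyldimethylsilyloxy)‑4‑chloro‑5‑[(4S)‑2,2‑dimethyl‑1,3‑dioxolan‑4‑yl]‑5‑hydroxy‑6,6‑dimethoxy‑3‑oxoheptanoate | CCOC(=O)CC(=O)C(Cl)[C@](O)([C@@H]1COC(C)(C)O1)C(OC)(OC)CO[Si](C)(C)C(C)(C)C
F6 | step 4 | ethyl (4RS,5S)‑4‑chloro‑5‑[(4S)‑2,2‑dimethyl‑1,3‑dioxolan‑4‑yl]‑5,7‑dihydroxy‑6,6‑dimethoxy‑3‑oxoheptanoate | CCOC(=O)CC(=O)C(Cl)[C@](O)([C@@H]1COC(C)(C)O1)C(OC)(OC)CO
F7 | step 4 | ethyl (4RS,5S)‑4‑chloro‑5‑[(4S)‑2,2‑dimethyl‑1,3‑dioxolan‑4‑yl]‑5‑hydroxy‑6,6‑dimethoxy‑3,7‑dioxoheptanoate | CCOC(=O)CC(=O)C(Cl)[C@](O)([C@@H]1COC(C)(C)O1)C(OC)(OC)C=O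
F8 | step 11 | [(1R,6S)‑1‑[(1R)‑1‑hydroxy‑2‑oxoethyl]‑2,2‑dimethoxy‑5‑oxo‑7‑oxabicyclo[4.1.0]hept‑3‑en‑4‑yl]methyl acetate | CC(=O)OCC1=CC(OC)(OC)[C@]2([C@@H](O)C=O)O[C@@H]2C1=O
F9 | step 11 | [(1R,6S)‑1‑[(1S,2E)‑1‑hydroxy‑3‑methyl‑4‑oxobut‑2‑en‑1‑yl]‑2,2‑dimethoxy‑5‑oxo‑7‑oxabicyclo[4.1.0]hept‑3‑en‑4‑yl]methyl acetate | CC(=O)OCC1=CC(OC)(OC)[C@]2([C@@H](O)/C=C(C)/C=O)O[C@@H]2C1=O
F10 | step 12 | (1S,2E,4E)‑1‑[(1R,6S)‑4‑(acetoxymethyl)‑2,2‑dimethoxy‑5‑oxo‑7‑oxabicyclo[4.1.0]hept‑3‑en‑1‑yl]‑5‑(1,3‑dioxolan‑2‑yl)‑3‑methylpenta‑2,4‑dien‑1‑yl acetate | CC(=O)OCC1=CC(OC)(OC)[C@]2([C@H](/C=C(C)/C=C/C3OCCO3)OC(C)=O)O[C@@H]2C1=O
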